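A direct plan would build on the aromatic ring of 5,7-dihydroxy-4-phenylcoumarin A1: reduce it to the (4S)-dihydrocoumarin, C-acylate with tigloyl chloride and close the cis-2,3-dimethylchromanone by oxa-Michael addition to give lactone A2.
It would then open the lactone, alkylate C6 reductively with the verbenone-derived cyclobutane aldehyde A3 to the 6-alkyl acylphloroglucinol A4, and end with a dearomatising C6-prenylation and ester hydrolysis.
Its weakest steps would be:
(a) the final dearomatising prenylation, which would have to create quaternary C6 face-selectively on the most valuable intermediate, without close precedent, without help from the remote stereocentres and against O-prenylation;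
(b) the oxa-Michael closure of the pyranone, which would leave C3 to a kinetic protonation into the less stable cis isomer and could revert, scrambling C2 and C3;
(c) the run of O-methylation, Friedel–Crafts acylation, O-demethylation and lactone opening, five or six steps that add no skeletal complexity and only steer regiochemistry on the phloroglucinol ring.

Plan of the new route (chromene numbering of the target: O1, C2, C3, C4, C4a, C5, C6, C7, C8, C8a):
The retrosynthesis cuts, in this order: C8–C(benzylic) with the acid (carbene annulation, last); C4a–C5 and C4a–C4 (key step); O1–C8a (oxa-Michael); C7–C8 (acyl alkynylation); C6–prenyl (phase-transfer alkylation).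
No aromatic ring is used: both core rings arise in step 12 from the acyclic triester 17, the pyranone first and the carbocycle second (the reverse order would give the same bicycle).
The enabling feature is the ring-fusion carbon C4a: it bears no hydrogen and its neighbours C4, C5 and C8a are all at the carbonyl oxidation level, so it can start as the methyl group of an enol ether and be acylated twice.
C6 is quaternary, so the C7 ketone activates only that methyl group, and O1 already sits on C8a, so the pyran cannot close the wrong way.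
C6 is set on a small acyclic malonate (step 6), C2 and C3 are set together by an aldol reaction and never re-formed, and no phenol or protecting group occurs, so none of the three weak steps arises.
Key step: step 12

Assumption: the sense of induction in steps 6 and 13 is assigned by analogy with model substrates; if either catalyst favours the opposite configuration, its pseudo-enantiomer (the cinchoninium salt) or enantiomer (the (5aR,10bS) triazolium salt) is used.

Step 1
Reactants: 1 (1S,5S)-(−)-verbenone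
Product: 3 (1S,3R)-3-acetyl-2,2-dimethylcyclobutane-1-carboxylic acid (cis-pinononic acid), via alpha-keto acid 2 (not isolated)
Conditions: RuCl3·xH2O (2 mol%), NaIO4 (4.2 equiv), EtOAc/MeCN/H2O, rt
Reagents that add atoms: sodium periodate, [Na+].[O-]I(=O)(=O)=O; water, O
Why: RuO4 generated in situ cleaves the enone C=C (Sharpless ruthenium tetroxide oxidation) and the α-keto acid 2 loses CO2 oxidatively, so both ring stereocentres come unchanged from the chiral pool.

Step 2
Reactants: 3 (1S,3R)-3-acetyl-2,2-dimethylcyclobutane-1-carboxylic acid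
Product: 4 (1S,3S)-2,2-dimethyl-3-(prop-1-en-2-yl)cyclobutane-1-carboxylic acid
Conditions: Ph3PCH3Br (2.6 equiv), KOtBu (2.4 equiv), THF, 0 °C to rt; 1 M HCl work-up
Reagents that add atoms: methyltriphenylphosphonium bromide, C[P+](c1ccccc1)(c1ccccc1)c1ccccc1.[Br-]
Why: Wittig methylenation of the methyl ketone on the potassium carboxylate, with the phosphonium salt kept in excess over the base so that no free alkoxide epimerises the ring carbon next to the ketone (its descriptor changes from R to S by CIP priority only).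

Step 3
Reactants: 4 (1S,3S)-2,2-dimethyl-3-(prop-1-en-2-yl)cyclobutane-1-carboxylic acid
Product: 5 [(1S,3S)-2,2-dimethyl-3-(prop-1-en-2-yl)cyclobutyl]methanol
Conditions: LiAlH4 (1.5 equiv), Et2O, 0 °C to rt; Rochelle salt
Reagents that add atoms: none
Why: Hydride reduction of the carboxylic acid to the primary alcohol, which leaves the isolated 1,1-disubstituted alkene and both ring stereocentres untouched.

Step 4
Reactants: 5 [(1S,3S)-2,2-dimethyl-3-(prop-1-en-2-yl)cyclobutyl]methanol
Product: 6 (1S,3S)-1-(iodomethyl)-2,2-dimethyl-3-(prop-1-en-2-yl)cyclobutane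
Conditions: PPh3 (1.3 equiv), imidazole (1.5 equiv), I2 (1.25 equiv, premixed), CH2Cl2, 0 °C to rt
Reagents that add atoms: iodine, II
Why: Appel-type iodination (Garegg–Samuelsson conditions), an SN2 displacement of the alkoxyphosphonium ion at the primary carbon, so that no cyclobutylcarbinyl cation and hence no ring expansion can arise.

Step 5
Reactants: 6 (1S,3S)-1-(iodomethyl)-2,2-dimethyl-3-(prop-1-en-2-yl)cyclobutane; 7 tert-butyl methyl malonate
Product: 8 1-tert-butyl 3-methyl 2-{[(1R,3S)-2,2-dimethyl-3-(prop-1-en-2-yl)cyclobutyl]methyl}propanedioate (both epimers at the malonate carbon)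
Conditions: 7 (2.0 equiv), NaH (1.9 equiv), DMF, 0 to 60 °C
Reagents that add atoms: none
Why: Malonic ester alkylation (SN2) of the sodium enolate of 7 by the primary iodide in a dipolar aprotic solvent, with excess malonate against dialkylation; the new malonate carbon is an epimeric mixture that is planarised again in step 6.

Step 6
Reactants: 8 1-tert-butyl 3-methyl 2-{[(1R,3S)-2,2-dimethyl-3-(prop-1-en-2-yl)cyclobutyl]methyl}propanedioate
Product: 9 1-tert-butyl 3-methyl (2S)-2-{[(1R,3S)-2,2-dimethyl-3-(prop-1-en-2-yl)cyclobutyl]methyl}-2-(3-methylbut-2-en-1-yl)propanedioate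
Conditions: prenyl bromide (1.5 equiv), N-(9-anthracenylmethyl)cinchonidinium chloride (10 mol%), 50% aq KOH, toluene, −20 °C
Reagents that add atoms: 1-bromo-3-methylbut-2-ene (prenyl bromide), CC(C)=CCBr
Why: Enantioselective phase-transfer alkylation of an α-monosubstituted mixed malonate, in which the chiral ammonium cation is ion-paired with the enolate whose tert-butyl and methyl ester groups differ strongly in size and lets prenyl bromide reach only one face, which sets quaternary C6 as S; since the cyclobutane is chiral, the minor isomer is a diastereomer and separable.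

Step 7
Reactants: 9 1-tert-butyl 3-methyl (2S)-2-{[(1R,3S)-2,2-dimethyl-3-(prop-1-en-2-yl)cyclobutyl]methyl}-2-(3-methylbut-2-en-1-yl)propanedioate
Product: 11 (2R)-2-{[(1R,3S)-2,2-dimethyl-3-(prop-1-en-2-yl)cyclobutyl]methyl}-2-(methoxycarbonyl)-5-methylhex-4-enoic acid, via trimethylsilyl ester 10 (not isolated)
Conditions: Me3SiOTf (2.0 equiv), 2,6-lutidine (3.0 equiv), CH2Cl2, 0 °C to rt; pH 4 citrate buffer
Reagents that add atoms: trimethylsilyl trifluoromethanesulfonate, C[Si](C)(C)OS(=O)(=O)C(F)(F)F (its Me3Si group is carried by 10 only)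
Why: Silyl triflate-mediated dealkylation of the tert-butyl ester (O-silylation, loss of isobutene), buffered by 2,6-lutidine so that no protic acid can protonate the isopropenylcyclobutane or the prenyl group, leaves the methyl ester intact and so tells apart the two carbonyl groups on C6 (free acid = future C7, methyl ester = future C5; the descriptor changes by CIP priority only).

Step 8
Reactants: 11 (2R)-2-{[(1R,3S)-2,2-dimethyl-3-(prop-1-en-2-yl)cyclobutyl]methyl}-2-(methoxycarbonyl)-5-methylhex-4-enoic acid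
Product: 13 methyl (2R)-2-{[(1R,3S)-2,2-dimethyl-3-(prop-1-en-2-yl)cyclobutyl]methyl}-2-(3-methylbut-2-en-1-yl)-3-oxohex-4-ynoate, via acid chloride 12 (not isolated)
Conditions: 1-chloro-N,N,2-trimethylprop-1-en-1-amine (1.2 equiv), CH2Cl2, 0 °C to rt; then propyne (3 equiv), PdCl2(PPh3)2 (2 mol%), CuI (4 mol%), Et3N (3 equiv), THF, rt
Reagents that add atoms: propyne, CC#C; 1-chloro-N,N,2-trimethylprop-1-en-1-amine, CC(C)=C(Cl)N(C)C (its chlorine is carried by 12 only)
Why: Neutral conversion of the acid into acid chloride 12 with the Ghosez reagent followed by acyl Sonogashira coupling with propyne gives the alkynyl ketone; C6 carries no hydrogen, so neither ketene formation nor epimerisation is possible.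

Step 9
Reactants: 14 (4S)-4-benzyl-3-propanoyl-1,3-oxazolidin-2-one
Product: 15 (4S)-4-benzyl-3-[(2S,3R)-3-hydroxy-2-methylbutanoyl]-1,3-oxazolidin-2-one
Conditions: Bu2BOTf (1.1 equiv), i-Pr2NEt (1.2 equiv), CH2Cl2, −78 °C; MeCHO (1.5 equiv), −78 to 0 °C; pH 7 buffer, MeOH, 30% H2O2
Reagents that add atoms: acetaldehyde, CC=O
Why: Evans syn-aldol reaction through the Z-boron enolate and a Zimmerman–Traxler transition state, in which the auxiliary sets both new stereocentres together as (2S,3R), the future C3 and C2 of the pyranone.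

Step 10
Reactants: 15 (4S)-4-benzyl-3-[(2S,3R)-3-hydroxy-2-methylbutanoyl]-1,3-oxazolidin-2-one
Product: 16 methyl (2S,3R)-3-hydroxy-2-methylbutanoate
Conditions: NaOMe (1.1 equiv), MeOH/CH2Cl2, −15 °C, 10 min; AcOH
Reagents that add atoms: sodium methoxide, [Na+].[O-]C
Why: Exocyclic methanolysis of the imide by methoxide at low temperature and short contact time releases the auxiliary and gives the methyl ester without retro-aldol cleavage or epimerisation.

Step 11
Reactants: 13 methyl (2R)-2-{[(1R,3S)-2,2-dimethyl-3-(prop-1-en-2-yl)cyclobutyl]methyl}-2-(3-methylbut-2-en-1-yl)-3-oxohex-4-ynoate; 16 methyl (2S,3R)-3-hydroxy-2-methylbutanoate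
Product: 17 methyl (2R)-2-{[(1R,3S)-2,2-dimethyl-3-(prop-1-en-2-yl)cyclobutyl]methyl}-5-{[(2R,3S)-4-methoxy-3-methyl-4-oxobutan-2-yl]oxy}-2-(3-methylbut-2-en-1-yl)-3-oxohex-4-enoate (E/Z not defined)
Conditions: 16 (1.1 equiv), KHMDS (1.05 equiv), THF, −78 °C; then 13, −78 to −40 °C; AcOH at −78 °C
Reagents that add atoms: none
Why: Oxa-Michael addition of the potassium alkoxide of 16 to the β-carbon (C8a) of the ynone, quenched cold, gives the β-alkoxy enone and thereby fixes the O1–C8a bond before any ring exists, so that the pyran oxygen has only one place to go.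

Step 12
Reactants: 17 methyl (2R)-2-{[(1R,3S)-2,2-dimethyl-3-(prop-1-en-2-yl)cyclobutyl]methyl}-5-{[(2R,3S)-4-methoxy-3-methyl-4-oxobutan-2-yl]oxy}-2-(3-methylbut-2-en-1-yl)-3-oxohex-4-enoate
Product: 19 (2R,3S,6R)-6-{[(1R,3S)-2,2-dimethyl-3-(prop-1-en-2-yl)cyclobutyl]methyl}-4-hydroxy-2,3-dimethyl-6-(3-methylbut-2-en-1-yl)-2H-chromene-5,7(3H,6H)-dione, via pyranone 18 (not isolated)
Conditions: LiHMDS (1.1 equiv), THF, −78 to 0 °C, then 50 °C; 1 M HCl to pH 3 at 0 °C
Reagents that add atoms: none
Why: Proposed new method: LiHMDS removes a proton from the C4a methyl group of 17, the only C–H acidified by the C7 ketone because C6 is quaternary and C8 is vinylic, and the lithium dienolate attacks the C4 methyl ester through its γ-carbon (6-exo-trig Claisen closure, C4–C4a) to give pyranone 18 with loss of methoxide. The methoxide deprotonates 18 to a vinylogous β-diketonate whose C4a carbon then attacks the C5 methyl ester (6-exo-trig Dieckmann closure, C4a–C5) to give the enolate of 19, so one equivalent of base serves both closures. The closest known reaction types are the γ-acylation of lithiated β-alkoxy enoates and dioxinones, the Baker–Venkataraman route to chromones and the biomimetic Claisen cyclisation of 3,5-dioxo esters to cyclohexane-1,3,5-triones. No stereocentre is formed: C2 and C3 come from the aldol unit and C6 from the malonate, C6 has no α-proton, and C3 is shielded after the first closure because the C4 carbonyl is then part of the delocalised anion. The step needs γ- rather than α-acylation and no β-elimination of the enol ether oxygen from a C3 carbanion; the first is expected from the known γ-selectivity of β-alkoxy dienolates towards carbonyl electrophiles, the second because the single equivalent of strong base is consumed by the more acidic, unhindered methyl group and passed on as methoxide, which is too weak to enolise the ester and cannot scramble the all-methyl esters. Because O1 is already bonded to C8a and C4a is the only carbon that can reach either ester through a six-membered transition state, both orders of closure lead to the same bicycle.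

Step 13
Reactants: 19 (2R,3S,6R)-6-{[(1R,3S)-2,2-dimethyl-3-(prop-1-en-2-yl)cyclobutyl]methyl}-4-hydroxy-2,3-dimethyl-6-(3-methylbut-2-en-1-yl)-2H-chromene-5,7(3H,6H)-dione; 20 3-phenylprop-2-ynal
Product: 22 (3S)-3-[(2R,3S,6R)-6-{[(1R,3S)-2,2-dimethyl-3-(prop-1-en-2-yl)cyclobutyl]methyl}-4-hydroxy-2,3-dimethyl-6-(3-methylbut-2-en-1-yl)-5,7-dioxo-3,5,6,7-tetrahydro-2H-chromen-8-yl]-3-phenylpropanoic acid (CNP0328119.1), via enol lactone 21 (not isolated)
Conditions: 20 (1.5 equiv), (5aS,10bR)-2-(2,4,6-trimethylphenyl)-5a,10b-dihydro-4H,6H-indeno[2,1-b][1,2,4]triazolo[4,3-d][1,4]oxazin-2-ium chloride (10 mol%), i-Pr2NEt (20 mol%), toluene, 4 Å MS, rt; then LiOH·H2O (4 equiv), THF/H2O, 0 °C; 1 M HCl to pH 3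
Reagents that add atoms: lithium hydroxide monohydrate, [Li+].[OH-].O
Why: Carbene-catalysed annulation in which the triazolylidene converts the ynal into an α,β-unsaturated acyl azolium, the C7 enol of 19 adds through C8 (its only free nucleophilic carbon) to the β-carbon on the face fixed by the chiral catalyst, which sets the benzylic centre as S, and the enol oxygen is then acylated to lactone 21, which hydroxide opens to the acid.

**Compound list**
1 | (1S,5S)-(−)-verbenone | CC1=CC(=O)[C@H]2C[C@@H]1C2(C)C | starting material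
2 | 2-[(1S,3R)-3-acetyl-2,2-dimethylcyclobutyl]-2-oxoacetic acid (in situ) | CC(=O)[C@@H]1C[C@H](C(=O)C(=O)O)C1(C)C | intermediate
3 | (1S,3R)-3-acetyl-2,2-dimethylcyclobutane-1-carboxylic acid (cis-pinononic acid) | CC(=O)[C@@H]1C[C@H](C(=O)O)C1(C)C | intermediate
4 | (1S,3S)-2,2-dimethyl-3-(prop-1-en-2-yl)cyclobutane-1-carboxylic acid | C=C(C)[C@@H]1C[C@H](C(=O)O)C1(C)C | intermediate
5 | [(1S,3S)-2,2-dimethyl-3-(prop-1-en-2-yl)cyclobutyl]methanol | C=C(C)[C@@H]1C[C@H](CO)C1(C)C | intermediate
6 | (1S,3S)-1-(iodomethyl)-2,2-dimethyl-3-(prop-1-en-2-yl)cyclobutane | C=C(C)[C@@H]1C[C@H](CI)C1(C)C | intermediate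
7 | tert-butyl methyl malonate (1-tert-butyl 3-methyl propanedioate) | COC(=O)CC(=O)OC(C)(C)C | starting material
8 | 1-tert-butyl 3-methyl 2-{[(1R,3S)-2,2-dimethyl-3-(prop-1-en-2-yl)cyclobutyl]methyl}propanedioate (epimers at the malonate carbon) | C=C(C)[C@@H]1C[C@H](CC(C(=O)OC)C(=O)OC(C)(C)C)C1(C)C | intermediate
9 | 1-tert-butyl 3-methyl (2S)-2-{[(1R,3S)-2,2-dimethyl-3-(prop-1-en-2-yl)cyclobutyl]methyl}-2-(3-methylbut-2-en-1-yl)propanedioate | C=C(C)[C@@H]1C[C@H](C[C@@](C(=O)OC(C)(C)C)(CC=C(C)C)C(=O)OC)C1(C)C | intermediate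
10 | 1-methyl 3-trimethylsilyl (2S)-2-{[(1R,3S)-2,2-dimethyl-3-(prop-1-en-2-yl)cyclobutyl]methyl}-2-(3-methylbut-2-en-1-yl)propanedioate (in situ) | C=C(C)[C@@H]1C[C@H](C[C@@](C(=O)O[Si](C)(C)C)(CC=C(C)C)C(=O)OC)C1(C)C | intermediate
11 | (2R)-2-{[(1R,3S)-2,2-dimethyl-3-(prop-1-en-2-yl)cyclobutyl]methyl}-2-(methoxycarbonyl)-5-methylhex-4-enoic acid | C=C(C)[C@@H]1C[C@H](C[C@@](C(=O)O)(CC=C(C)C)C(=O)OC)C1(C)C | intermediate
12 | methyl (2S)-2-(chlorocarbonyl)-2-{[(1R,3S)-2,2-dimethyl-3-(prop-1-en-2-yl)cyclobutyl]methyl}-5-methylhex-4-enoate (in situ) | C=C(C)[C@@H]1C[C@H](C[C@@](C(=O)Cl)(CC=C(C)C)C(=O)OC)C1(C)C | intermediate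
13 | methyl (2R)-2-{[(1R,3S)-2,2-dimethyl-3-(prop-1-en-2-yl)cyclobutyl]methyl}-2-(3-methylbut-2-en-1-yl)-3-oxohex-4-ynoate | C=C(C)[C@@H]1C[C@H](C[C@@](C(=O)C#CC)(CC=C(C)C)C(=O)OC)C1(C)C | intermediate
14 | (4S)-4-benzyl-3-propanoyl-1,3-oxazolidin-2-one | CCC(=O)N1C(=O)OC[C@@H]1Cc1ccccc1 | starting material
15 | (4S)-4-benzyl-3-[(2S,3R)-3-hydroxy-2-methylbutanoyl]-1,3-oxazolidin-2-one | O=C(N1C(=O)OC[C@@H]1Cc1ccccc1)[C@@H](C)[C@@H](C)O | intermediate
16 | methyl (2S,3R)-3-hydroxy-2-methylbutanoate | COC(=O)[C@@H](C)[C@@H](C)O | intermediate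
17 | methyl (2R)-2-{[(1R,3S)-2,2-dimethyl-3-(prop-1-en-2-yl)cyclobutyl]methyl}-5-{[(2R,3S)-4-methoxy-3-methyl-4-oxobutan-2-yl]oxy}-2-(3-methylbut-2-en-1-yl)-3-oxohex-4-enoate (E/Z not defined) | C=C(C)[C@@H]1C[C@H](C[C@@](C(=O)C=C(C)O[C@H](C)[C@H](C)C(=O)OC)(CC=C(C)C)C(=O)OC)C1(C)C | intermediate
18 | methyl (2R)-2-{[(1R,3S)-2,2-dimethyl-3-(prop-1-en-2-yl)cyclobutyl]methyl}-4-[(2R,3S)-2,3-dimethyl-4-oxo-3,4-dihydro-2H-pyran-6-yl]-2-(3-methylbut-2-en-1-yl)-3-oxobutanoate (in situ) | C=C(C)[C@@H]1C[C@H](C[C@@](C(=O)CC2=CC(=O)[C@@H](C)[C@@H](C)O2)(CC=C(C)C)C(=O)OC)C1(C)C | intermediate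
19 | (2R,3S,6R)-6-{[(1R,3S)-2,2-dimethyl-3-(prop-1-en-2-yl)cyclobutyl]methyl}-4-hydroxy-2,3-dimethyl-6-(3-methylbut-2-en-1-yl)-2H-chromene-5,7(3H,6H)-dione | C=C(C)[C@@H]1C[C@H](C[C@@]2(CC=C(C)C)C(=O)C3=C(O)[C@@H](C)[C@@H](C)OC3=CC2=O)C1(C)C | intermediate
20 | 3-phenylprop-2-ynal | O=CC#Cc1ccccc1 | starting material
21 | (2R,3S,6R,10S)-6-{[(1R,3S)-2,2-dimethyl-3-(prop-1-en-2-yl)cyclobutyl]methyl}-2,3-dimethyl-6-(3-methylbut-2-en-1-yl)-10-phenyl-2,3,9,10-tetrahydro-4H,8H-pyrano[2,3-f]chromene-4,5,8(6H)-trione (enol δ-lactone of the target through the C7 oxygen, in situ) | C=C(C)[C@@H]1C[C@H](C[C@@]2(CC=C(C)C)C(=O)C3=C(O[C@H](C)[C@H](C)C3=O)C4=C2OC(=O)C[C@H]4c2ccccc2)C1(C)C | intermediate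
22 | (3S)-3-[(2R,3S,6R)-6-{[(1R,3S)-2,2-dimethyl-3-(prop-1-en-2-yl)cyclobutyl]methyl}-4-hydroxy-2,3-dimethyl-6-(3-methylbut-2-en-1-yl)-5,7-dioxo-3,5,6,7-tetrahydro-2H-chromen-8-yl]-3-phenylpropanoic acid | C=C(C)[C@@H]1C[C@H](C[C@@]2(CC=C(C)C)C(=O)C3=C(O)[C@@H](C)[C@@H](C)OC3=C([C@@H](CC(=O)O)c3ccccc3)C2=O)C1(C)C | target

Total step count: 13. Longest linear sequence: 11 steps (steps 1–8, 11, 12, 13).

Steps most likely to fail:

Step 12 (labelled). The C3 proton could be removed instead of the methyl proton, followed by β-elimination of the enol ether oxygen; the dienolate could acylate through its α-carbon; or the second closure onto the hindered C5 ester could stall. The fallback uses known reactions only and runs from 11 and 15 back to 18. Acid chloride 12 (from 11) would be C-acylated onto the lithium enolate of acetone (2.2 equiv, THF, −78 °C) to give the 1,3-diketone methyl (2R)-2-{[(1R,3S)-2,2-dimethyl-3-(prop-1-en-2-yl)cyclobutyl]methyl}-2-(3-methylbut-2-en-1-yl)-3,5-dioxohexanoate F1. Aldol adduct 15 would be converted with AlMe3/MeNHOMe·HCl into the Weinreb amide (2S,3R)-3-hydroxy-N-methoxy-N,2-dimethylbutanamide F2 and silylated (Et3SiCl, imidazole) to (2S,3R)-N-methoxy-N,2-dimethyl-3-[(triethylsilyl)oxy]butanamide F3. The dianion of F1 (LDA, 2.2 equiv, −78 °C; only its terminal methyl group carries γ-protons) would be acylated by F3 to the protected hydroxy triketone methyl (2R,8S,9R)-2-{[(1R,3S)-2,2-dimethyl-3-(prop-1-en-2-yl)cyclobutyl]methyl}-8-methyl-2-(3-methylbut-2-en-1-yl)-3,5,7-trioxo-9-[(triethylsilyl)oxy]decanoate F4. PPTS in MeOH would remove the silyl group and cyclodehydrate the δ-hydroxy β-diketone to pyranone 18 (the hydroxyl can reach only C8a through a six-membered ring), and NaOMe in MeOH would then effect the Claisen closure to 19.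

Step 6. The ion-paired enolate could show poor facial selectivity because its α-substituent is aliphatic. The fallback runs from 6 back to 11 by enzymatic desymmetrisation. Iodide 6 would alkylate dimethyl malonate (NaH, DMF) to dimethyl 2-{[(1R,3S)-2,2-dimethyl-3-(prop-1-en-2-yl)cyclobutyl]methyl}propanedioate F5, and prenylation (NaH, prenyl bromide, THF) would give dimethyl 2-{[(1R,3S)-2,2-dimethyl-3-(prop-1-en-2-yl)cyclobutyl]methyl}-2-(3-methylbut-2-en-1-yl)propanedioate F6, in which C6 is not yet a stereocentre. Pig liver esterase (pH 7.5 phosphate buffer, 10% DMSO) would hydrolyse one of the two diastereotopic methyl esters to half-acid 11. Because the cyclobutane is chiral, any wrong isomer is a diastereomer and could be removed by crystallisation of the (R)-1-phenylethylammonium salt.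

Step 13. Facial selectivity at the benzylic carbon could be poor on this hindered enol, or the enol could be O-acylated without C–C bond formation. The fallback runs from 19 back to 21 by iminium catalysis. Cinnamaldehyde and the enantiomer of 2-[diphenyl(trimethylsilyloxy)methyl]pyrrolidine that gives the (S)-benzylic carbon (10 mol%, CH2Cl2, rt) would give the Michael adduct as its cyclic hemiacetal, the lactol (2R,3S,6R,10S)-6-{[(1R,3S)-2,2-dimethyl-3-(prop-1-en-2-yl)cyclobutyl]methyl}-8-hydroxy-2,3-dimethyl-6-(3-methylbut-2-en-1-yl)-10-phenyl-2,3,9,10-tetrahydro-4H,8H-pyrano[2,3-f]chromene-4,5(6H)-dione F7. Ag2CO3 on Celite (toluene, 80 °C) would oxidise the lactol to lactone 21, which is opened with LiOH as in step 13.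

Further compounds
F1 | step 12 | methyl (2R)-2-{[(1R,3S)-2,2-dimethyl-3-(prop-1-en-2-yl)cyclobutyl]methyl}-2-(3-methylbut-2-en-1-yl)-3,5-dioxohexanoate | C=C(C)[C@@H]1C[C@H](C[C@@](C(=O)CC(C)=O)(CC=C(C)C)C(=O)OC)C1(C)C
F2 | step 12 | (2S,3R)-3-hydroxy-N-methoxy-N,2-dimethylbutanamide | CON(C)C(=O)[C@@H](C)[C@@H](C)O
F3 | step 12 | (2S,3R)-N-methoxy-N,2-dimethyl-3-[(triethylsilyl)oxy]butanamide | CON(C)C(=O)[C@@H](C)[C@@H](C)O[Si](CC)(CC)CC
F4 | step 12 | methyl (2R,8S,9R)-2-{[(1R,3S)-2,2-dimethyl-3-(prop-1-en-2-yl)cyclobutyl]methyl}-8-methyl-2-(3-methylbut-2-en-1-yl)-3,5,7-trioxo-9-[(triethylsilyl)oxy]decanoate | C=C(C)[C@@H]1C[C@H](C[C@@](C(=O)CC(=O)CC(=O)[C@@H](C)[C@@H](C)O[Si](CC)(CC)CC)(CC=C(C)C)C(=O)OC)C1(C)C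
F5 | step 6 | dimethyl 2-{[(1R,3S)-2,2-dimethyl-3-(prop-1-en-2-yl)cyclobutyl]methyl}propanedioate | C=C(C)[C@@H]1C[C@H](CC(C(=O)OC)C(=O)OC)C1(C)C
F6 | step 6 | dimethyl 2-{[(1R,3S)-2,2-dimethyl-3-(prop-1-en-2-yl)cyclobutyl]methyl}-2-(3-methylbut-2-en-1-yl)propanedioate | C=C(C)[C@@H]1C[C@H](CC(CC=C(C)C)(C(=O)OC)C(=O)OC)C1(C)C
F7 | step 13 | (2R,3S,6R,10S)-6-{[(1R,3S)-2,2-dimethyl-3-(prop-1-en-2-yl)cyclobutyl]methyl}-8-hydroxy-2,3-dimethyl-6-(3-methylbut-2-en-1-yl)-10-phenyl-2,3,9,10-tetrahydro-4H,8H-pyrano[2,3-f]chromene-4,5(6H)-dione (anomers at C8) | C=C(C)[C@@H]1C[C@H](C[C@@]2(CC=C(C)C)C(=O)C3=C(O[C@H](C)[C@H](C)C3=O)C4=C2OC(O)C[C@H]4c2ccccc2)C1(C)C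
A1 | direct plan | 5,7-dihydroxy-4-phenylcoumarin | O=c1cc(-c2ccccc2)c2c(O)cc(O)cc2o1
A2 | direct plan | (2R,3S,10S)-5-hydroxy-2,3-dimethyl-10-phenyl-2,3,9,10-tetrahydro-4H,8H-pyrano[2,3-f]chromene-4,8-dione | C[C@H]1Oc2c3c(cc(O)c2C(=O)[C@H]1C)OC(=O)C[C@H]3c1ccccc1
A3 | direct plan | (1S,3S)-2,2-dimethyl-3-(prop-1-en-2-yl)cyclobutane-1-carbaldehyde | C=C(C)[C@@H]1C[C@H](C=O)C1(C)C
A4 | direct plan | methyl (3S)-3-[(2R,3S)-6-{[(1R,3S)-2,2-dimethyl-3-(prop-1-en-2-yl)cyclobutyl]methyl}-5,7-dihydroxy-2,3-dimethyl-4-oxo-3,4-dihydro-2H-chromen-8-yl]-3-phenylpropanoate | C[C@H]1Oc2c([C@@H](CC(=O)OC)c3ccccc3)c(O)c(C[C@H]3C[C@@H](C(C)=C)C3(C)C)c(O)c2C(=O)[C@H]1C
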